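**Plan**

- Retrosynthesis: set aside the two silyl groups and the C6 ester (ester ← 6β-alcohol ← 6-ketone ← 6-nitro group), then cut ring B at C5–C10 and C6–C7.
- Enabling feature: ring B is a cyclohexene whose C8=C9 double bond lies opposite the C5–C6 bond, so C7=C8–C9=C10 is a diene and C5=C6 a dienophile; the C1–C4 chain of ring A already links C10 to C5 as a four-atom tether. A nitro group on C6 is the temporary activator (ketene equivalent) and the C7 silyloxy group is the future 7-OH.
- Forward, the chain is joined first: side-chain iodide (C11–C16) alkylates ethyl acetoacetate (C8, C9, C10, C20); an (E)-enol triflate and B-alkyl Suzuki coupling with the C1–C5 unit fix the tetrasubstituted C9=C10 alkene; C17 and C7 are added at the ester carbon and C6 by a Henry reaction.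
- Rings A and B then close together in one intramolecular Diels–Alder step; nitro-to-ketone unmasking, reduction, acylation and desilylation finish the route.
- Stereochemistry: C5, C7 and C10 (relative) from the alkene geometries of the triene and the endo/anti transition state; the absolute sense from a chiral hydrogen-bond-donor catalyst; C6 from α-face hydride attack on the 6-ketone; the side-chain (E)-alkene from the starting enynol.

Key step: step 13

Remark: labdane numbering of the target is used for all atoms, also in acyclic intermediates (C1–C10 decalin, C11–C16 side chain, C17 on C8, C18/C19 on C4, C20 on C10); α is the face opposite the C10 methyl group, labdane names imply the (5S,10S) trans-fused skeleton, and the target is (5S,6S,7S,10S). Compounds 15–19 are racemic at the oxirane carbon (17 and 18 are diastereomer mixtures); these centers are erased before the key step.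

**Route**

Step 1
Reactants: 1 (2E)-3-methylpent-2-en-4-yn-1-ol
Product: 2 tert-butyl{[(2E)-3-methylpent-2-en-4-yn-1-yl]oxy}diphenylsilane
Conditions: TBDPSCl, imidazole, CH2Cl2, 0 °C to rt
Reagents that add atoms: tert-butyl(chloro)diphenylsilane CC(C)(C)[Si](Cl)(c1ccccc1)c1ccccc1
Why: Silyl ether protection of a primary allylic alcohol with a group robust enough for all later acidic, basic and organometallic steps; the (E)-alkene is bought in and not touched.

Step 2
Reactants: 2 tert-butyl{[(2E)-3-methylpent-2-en-4-yn-1-yl]oxy}diphenylsilane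
Product: 3 tert-butyl{[(2E)-3-methylpenta-2,4-dien-1-yl]oxy}diphenylsilane
Conditions: H2 (1 atm), Pd/CaCO3 poisoned with Pb(OAc)2, quinoline, hexane–EtOAc, rt, stopped after 1 equiv
Reagents that add atoms: none
Why: Semihydrogenation of a terminal alkyne over poisoned palladium should stop at the 1,3-diene and leave the trisubstituted (E)-alkene unchanged.

Step 3
Reactants: 3 tert-butyl{[(2E)-3-methylpenta-2,4-dien-1-yl]oxy}diphenylsilane
Product: 5 (3E)-5-[(tert-butyldiphenylsilyl)oxy]-3-methylpent-3-en-1-ol, via alkylborane 4 (not isolated)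
Conditions: 9-BBN, THF, 0 °C to rt; then NaOH (aq), H2O2, 0 °C to rt
Reagents that add atoms: 9-borabicyclo[3.3.1]nonane B1C2CCCC1CCC2 (boron stays in 4 only); hydrogen peroxide OO
Why: Anti-Markovnikov hydroboration–oxidation, in which the bulky borane should attack only the monosubstituted terminus of the diene and give the primary homoallylic alcohol.

Step 4
Reactants: 5 (3E)-5-[(tert-butyldiphenylsilyl)oxy]-3-methylpent-3-en-1-ol
Product: 6 tert-butyl{[(2E)-5-iodo-3-methylpent-2-en-1-yl]oxy}diphenylsilane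
Conditions: I2, PPh3, imidazole, CH2Cl2, 0 °C to rt
Reagents that add atoms: iodine II
Why: Appel-type iodination of a primary alcohol through its alkoxyphosphonium salt, which is compatible with the alkene and the silyl ether.

Step 5
Reactants: 6 tert-butyl{[(2E)-5-iodo-3-methylpent-2-en-1-yl]oxy}diphenylsilane; 7 ethyl 3-oxobutanoate
Product: 8 ethyl (5E)-2-acetyl-7-[(tert-butyldiphenylsilyl)oxy]-5-methylhept-5-enoate
Conditions: NaH, THF–DMF, 0 °C; then 6, 60 °C
Reagents that add atoms: none
Why: Acetoacetic ester C-alkylation of the soft sodium enolate with a primary iodide, which should prefer substitution to elimination; the new center is racemic and is planarised in the next step.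

Step 6
Reactants: 8 ethyl (5E)-2-acetyl-7-[(tert-butyldiphenylsilyl)oxy]-5-methylhept-5-enoate
Product: 9 ethyl (2E)-2-{(3E)-5-[(tert-butyldiphenylsilyl)oxy]-3-methylpent-3-en-1-yl}-3-{[(trifluoromethyl)sulfonyl]oxy}but-2-enoate
Conditions: Tf2O, Me4NOH (aq), toluene, 5 °C
Reagents that add atoms: trifluoromethanesulfonic anhydride O=S(=O)(OS(=O)(=O)C(F)(F)F)C(F)(F)F
Why: Stereoselective O-triflation of a β-keto ester enolate, where the non-coordinating tetraalkylammonium counter-ion should favour the unchelated enolate and hence the (E)-enol triflate (OTf trans to CO2Et), the geometry that later puts the C1 chain trans to C8.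

Step 7
Reactants: 9 ethyl (2E)-2-{(3E)-5-[(tert-butyldiphenylsilyl)oxy]-3-methylpent-3-en-1-yl}-3-{[(trifluoromethyl)sulfonyl]oxy}but-2-enoate; 10 2,2-dimethylpent-4-enal
Product: 12 ethyl (2E)-2-{(3E)-5-[(tert-butyldiphenylsilyl)oxy]-3-methylpent-3-en-1-yl}-8-hydroxy-3,7,7-trimethyloct-2-enoate, via bis(boryl) intermediate 11 (not isolated)
Conditions: 10, 9-BBN (2.2 equiv), THF, 0 °C to rt; then 9, Pd(dppf)Cl2 (5 mol %), K3PO4 (aq), DMF, rt to 50 °C
Reagents that add atoms: 9-borabicyclo[3.3.1]nonane B1C2CCCC1CCC2 (boron stays in 11 only)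
Why: The borane reduces the aldehyde to a borinate-masked neopentyl alcohol and hydroborates the terminal alkene, and the primary alkylborane then undergoes B-alkyl Suzuki–Miyaura coupling with the enol triflate with retention, which fixes the tetrasubstituted C9=C10 alkene with the C20 methyl cis to C8.

Step 8
Reactants: 12 ethyl (2E)-2-{(3E)-5-[(tert-butyldiphenylsilyl)oxy]-3-methylpent-3-en-1-yl}-8-hydroxy-3,7,7-trimethyloct-2-enoate
Product: 14 (3E)-3-{(3E)-5-[(tert-butyldiphenylsilyl)oxy]-3-methylpent-3-en-1-yl}-9-hydroxy-4,8,8-trimethylnon-3-en-2-one, via dilithium silyl enolate 13 (not isolated)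
Conditions: Me3SiCH2Li (4 equiv), THF–pentane, −78 to 0 °C; then MeOH, rt
Reagents that add atoms: (trimethylsilyl)methyllithium [Li]C[Si](C)(C)C
Why: Ester to methyl ketone conversion, in which the α-silyl ketone formed by acyl substitution is deprotonated at once to its enolate, blocking a second addition, and methanolysis then removes silicon to leave C17 as the ketone methyl.

Step 9
Reactants: 14 (3E)-3-{(3E)-5-[(tert-butyldiphenylsilyl)oxy]-3-methylpent-3-en-1-yl}-9-hydroxy-4,8,8-trimethylnon-3-en-2-one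
Product: 15 (6E,10E)-12-[(tert-butyldiphenylsilyl)oxy]-2,2,6,10-tetramethyl-7-(2-methyloxiran-2-yl)dodeca-6,10-dien-1-ol
Conditions: Me3S+ I−, n-BuLi, THF, −10 °C to rt
Reagents that add atoms: trimethylsulfonium iodide C[S+](C)C.[I-]
Why: Corey–Chaykovsky epoxidation, in which the small sulfonium ylide adds 1,2 to the hindered, twisted enone carbonyl and brings in C7 as a masked aldehyde that is not yet a diene, so no cycloaddition can occur before the nitroalkene is in place.

Step 10
Reactants: 15 (6E,10E)-12-[(tert-butyldiphenylsilyl)oxy]-2,2,6,10-tetramethyl-7-(2-methyloxiran-2-yl)dodeca-6,10-dien-1-ol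
Product: 16 (6E,10E)-12-[(tert-butyldiphenylsilyl)oxy]-2,2,6,10-tetramethyl-7-(2-methyloxiran-2-yl)dodeca-6,10-dienal
Conditions: Dess–Martin periodinane, pyridine, CH2Cl2, 0 °C to rt
Reagents that add atoms: none
Why: Dess–Martin oxidation of the neopentyl primary alcohol to the non-enolisable C5 aldehyde under buffered conditions that spare the acid-sensitive vinyl epoxide.

Step 11
Reactants: 16 (6E,10E)-12-[(tert-butyldiphenylsilyl)oxy]-2,2,6,10-tetramethyl-7-(2-methyloxiran-2-yl)dodeca-6,10-dienal
Product: 19 tert-butyl{[(2E,6E,12E)-3,7,11,11-tetramethyl-6-(2-methyloxiran-2-yl)-13-nitrotrideca-2,6,12-trien-1-yl]oxy}diphenylsilane, via nitro alcohol 17 (not isolated), via mesylate 18 (not isolated)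
Conditions: MeNO2 (10 equiv), 1,1,3,3-tetramethylguanidine (0.2 equiv), THF, 0 °C to rt; evaporate; MsCl, Et3N, CH2Cl2, −20 to 0 °C
Reagents that add atoms: nitromethane C[N+](=O)[O-]; methanesulfonyl chloride CS(=O)(=O)Cl (its atoms stay in 18 only)
Why: Henry reaction of the non-enolisable aldehyde followed by mesylation and E1cB elimination should give the thermodynamically favoured (E)-nitroalkene, which brings in C6 and cannot deconjugate because C4 is quaternary.

Step 12
Reactants: 19 tert-butyl{[(2E,6E,12E)-3,7,11,11-tetramethyl-6-(2-methyloxiran-2-yl)-13-nitrotrideca-2,6,12-trien-1-yl]oxy}diphenylsilane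
Product: 21 tert-butyl({(1E,3E,9E)-3-{(3E)-5-[(tert-butyldiphenylsilyl)oxy]-3-methylpent-3-en-1-yl}-2,4,8,8-tetramethyl-10-nitrodeca-1,3,9-trien-1-yl}oxy)dimethylsilane, via aldehyde 20 (not isolated)
Conditions: BF3·OEt2 (0.3 equiv), CH2Cl2, −78 °C; then Et3N, TBSOTf, −78 to −20 °C; cold NaHCO3 work-up, used at once
Reagents that add atoms: tert-butyldimethylsilyl trifluoromethanesulfonate CC(C)(C)[Si](C)(C)OS(=O)(=O)C(F)(F)F
Why: Lewis-acid Meinwald rearrangement of the 2,2-disubstituted vinyl epoxide (ionisation to the allylic tertiary cation, 1,2-hydride shift) gives the α-methyl β,γ-unsaturated aldehyde, and soft enolisation with silyl triflate and amine then gives the 1-silyloxy diene with the silyloxy group trans to the bulky C9 substituent (7E), the C9=C10 geometry being untouched.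

Step 13
Reactants: 21 tert-butyl({(1E,3E,9E)-3-{(3E)-5-[(tert-butyldiphenylsilyl)oxy]-3-methylpent-3-en-1-yl}-2,4,8,8-tetramethyl-10-nitrodeca-1,3,9-trien-1-yl}oxy)dimethylsilane
Product: 22 7α-[(tert-butyldimethylsilyl)oxy]-15-[(tert-butyldiphenylsilyl)oxy]-6α-nitrolabda-8,13E-diene
Conditions: chiral 2-arylpyrrolidine tert-leucine amido-thiourea bearing an N'-3,5-bis(trifluoromethyl)phenyl group (15 mol %, the antipode that leads to 22), toluene, 4 Å MS, −30 to 0 °C
Reagents that add atoms: none
Why: Proposed new method: the thiourea binds the nitro group of the (E)-nitroalkene through two hydrogen bonds and lowers its LUMO, and the electron-rich 1-silyloxy diene adds in an asynchronous, concerted [4+2] cycloaddition in which the nucleophilic diene terminus C10 bonds to C5 slightly ahead of the C7–C6 bond. The closest known reactions are the thermal type-1 intramolecular Diels–Alder reaction of (E)-1-nitro-1,7,9-decatrienes, which gives trans-fused nitro decalins, and hydrogen-bond-donor-catalysed enantioselective Diels–Alder and Michael reactions of nitroalkenes; only their union in an enantioselective intramolecular case is untested. Ring B closes as the six-membered ring of the [4+2] process, and ring A closes in the same event through the C5–C10 bond, the C1–C4 chain acting as a four-atom tether in a chair-like arrangement. Relative configuration follows from suprafacial addition: the C9=C10 alkene carries the C20 methyl cis to C8 ("inside") and the tether "outside", the (7E) silyloxy group is "outside", and the nitro group reacts endo with the tether exo, so the C10 methyl should be β, H5 α (trans fusion), the nitro group 6α and the silyloxy group 7α; the absolute sense should come from the chiral pocket of the catalyst, which leaves one face of the bound nitroalkene open to the tethered diene. The step needs trans over cis fusion, secured by the endo preference of the (E)-nitro group, and catalyst control over the uncatalysed pathway, helped by the low temperature and by both new bonds joining fully substituted or neopentyl carbons; any minor (7Z) dienol ether cannot reach the s-cis conformation because its silyloxy group would collide with the C20 methyl, and so stays behind.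

Step 14
Reactants: 22 7α-[(tert-butyldimethylsilyl)oxy]-15-[(tert-butyldiphenylsilyl)oxy]-6α-nitrolabda-8,13E-diene
Product: 24 7α-[(tert-butyldimethylsilyl)oxy]-15-[(tert-butyldiphenylsilyl)oxy]labda-8,13E-dien-6-one, via oxime 23 (not isolated)
Conditions: SnCl2, PhSH, Et3N, MeCN, rt; then TiCl3 (aq), NH4OAc (pH 6), THF, rt
Reagents that add atoms: water O
Why: A reductive Nef-type sequence in which the tin thiolate complex deoxygenates the secondary nitro group to the oxime and buffered trivalent titanium then cleaves the N–O bond and the imine is hydrolysed, which unmasks the C6 ketone without a free nitronate that could expel the C7 silyloxy group.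

Step 15
Reactants: 24 7α-[(tert-butyldimethylsilyl)oxy]-15-[(tert-butyldiphenylsilyl)oxy]labda-8,13E-dien-6-one
Product: 25 7α-[(tert-butyldimethylsilyl)oxy]-15-[(tert-butyldiphenylsilyl)oxy]labda-8,13E-dien-6β-ol
Conditions: LiAlH4, Et2O, −78 to −20 °C
Reagents that add atoms: none
Why: Hydride reduction under steric approach control, in which the β face of C6 is screened by the syn-axial C20 and C4β methyl groups as in other 6-oxo terpenoids, so hydride should enter from the α face and give the axial 6β-alcohol.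

Step 16
Reactants: 25 7α-[(tert-butyldimethylsilyl)oxy]-15-[(tert-butyldiphenylsilyl)oxy]labda-8,13E-dien-6β-ol
Product: 27 7α-[(tert-butyldimethylsilyl)oxy]-15-[(tert-butyldiphenylsilyl)oxy]labda-8,13E-dien-6β-yl 3-methylbutanoate, via lithium alkoxide 26 (not isolated)
Conditions: LiN(SiMe3)2, THF, −78 °C; then 3-methylbutanoyl chloride, −78 to 0 °C
Reagents that add atoms: 3-methylbutanoyl chloride CC(C)CC(Cl)=O; lithium bis(trimethylsilyl)amide [Li]N([Si](C)(C)C)[Si](C)(C)C (lithium stays in 26 only)
Why: Acylation of the pre-formed lithium alkoxide with the acid chloride, chosen because the axial 6β-hydroxyl between two syn-axial methyl groups is too hindered for amine-catalysed acylation, while the anti arrangement of O6 and O7 should prevent silyl migration.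

Step 17
Reactants: 27 7α-[(tert-butyldimethylsilyl)oxy]-15-[(tert-butyldiphenylsilyl)oxy]labda-8,13E-dien-6β-yl 3-methylbutanoate
Product: 28 (5S,6S,7S,10S)-7,15-dihydroxylabda-8,13E-dien-6-yl 3-methylbutanoate
Conditions: Bu4NF, AcOH, THF, 0 °C to rt
Reagents that add atoms: none
Why: Fluoride-mediated global desilylation buffered with acetic acid should free both hydroxyls while the hindered ester stays in place, the anti 6,7-relationship preventing acyl migration.

**Compound list**

1 | (2E)-3-methylpent-2-en-4-yn-1-ol | C#C/C(C)=C/CO | starting material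
2 | tert-butyl{[(2E)-3-methylpent-2-en-4-yn-1-yl]oxy}diphenylsilane | C#C/C(C)=C/CO[Si](c1ccccc1)(c1ccccc1)C(C)(C)C | intermediate
3 | tert-butyl{[(2E)-3-methylpenta-2,4-dien-1-yl]oxy}diphenylsilane | C=C/C(C)=C/CO[Si](c1ccccc1)(c1ccccc1)C(C)(C)C | intermediate
4 | 9-{(3E)-5-[(tert-butyldiphenylsilyl)oxy]-3-methylpent-3-en-1-yl}-9-borabicyclo[3.3.1]nonane | B1(CC/C(C)=C/CO[Si](c3ccccc3)(c4ccccc4)C(C)(C)C)C2CCCC1CCC2 | intermediate
5 | (3E)-5-[(tert-butyldiphenylsilyl)oxy]-3-methylpent-3-en-1-ol | OCC/C(C)=C/CO[Si](c1ccccc1)(c1ccccc1)C(C)(C)C | intermediate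
6 | tert-butyl{[(2E)-5-iodo-3-methylpent-2-en-1-yl]oxy}diphenylsilane | ICC/C(C)=C/CO[Si](c1ccccc1)(c1ccccc1)C(C)(C)C | intermediate
7 | ethyl 3-oxobutanoate | CCOC(=O)CC(C)=O | starting material
8 | ethyl (5E)-2-acetyl-7-[(tert-butyldiphenylsilyl)oxy]-5-methylhept-5-enoate (racemic at C2) | CCOC(=O)C(CC/C(C)=C/CO[Si](c1ccccc1)(c1ccccc1)C(C)(C)C)C(C)=O | intermediate
9 | ethyl (2E)-2-{(3E)-5-[(tert-butyldiphenylsilyl)oxy]-3-methylpent-3-en-1-yl}-3-{[(trifluoromethyl)sulfonyl]oxy}but-2-enoate | CCOC(=O)/C(CC/C(C)=C/CO[Si](c1ccccc1)(c1ccccc1)C(C)(C)C)=C(\C)OS(=O)(=O)C(F)(F)F | intermediate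
10 | 2,2-dimethylpent-4-enal | C=CCC(C)(C)C=O | starting material
11 | 9-{5-[(9-borabicyclo[3.3.1]nonan-9-yl)oxy]-4,4-dimethylpentyl}-9-borabicyclo[3.3.1]nonane | CC(C)(CCCB1C2CCCC1CCC2)COB1C2CCCC1CCC2 | intermediate
12 | ethyl (2E)-2-{(3E)-5-[(tert-butyldiphenylsilyl)oxy]-3-methylpent-3-en-1-yl}-8-hydroxy-3,7,7-trimethyloct-2-enoate | CCOC(=O)/C(CC/C(C)=C/CO[Si](c1ccccc1)(c1ccccc1)C(C)(C)C)=C(\C)CCCC(C)(C)CO | intermediate
13 | dilithium salt (C9-alkoxide and enolate) of (3E)-3-{(3E)-5-[(tert-butyldiphenylsilyl)oxy]-3-methylpent-3-en-1-yl}-9-hydroxy-4,8,8-trimethyl-1-(trimethylsilyl)non-3-en-2-one | [Li+].[Li+].[O-]C(=C[Si](C)(C)C)/C(CC/C(C)=C/CO[Si](c1ccccc1)(c1ccccc1)C(C)(C)C)=C(\C)CCCC(C)(C)C[O-] | intermediate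
14 | (3E)-3-{(3E)-5-[(tert-butyldiphenylsilyl)oxy]-3-methylpent-3-en-1-yl}-9-hydroxy-4,8,8-trimethylnon-3-en-2-one | CC(=O)/C(CC/C(C)=C/CO[Si](c1ccccc1)(c1ccccc1)C(C)(C)C)=C(\C)CCCC(C)(C)CO | intermediate
15 | (6E,10E)-12-[(tert-butyldiphenylsilyl)oxy]-2,2,6,10-tetramethyl-7-(2-methyloxiran-2-yl)dodeca-6,10-dien-1-ol (racemic at the oxirane carbon) | CC1(CO1)/C(CC/C(C)=C/CO[Si](c2ccccc2)(c2ccccc2)C(C)(C)C)=C(\C)CCCC(C)(C)CO | intermediate
16 | (6E,10E)-12-[(tert-butyldiphenylsilyl)oxy]-2,2,6,10-tetramethyl-7-(2-methyloxiran-2-yl)dodeca-6,10-dienal | CC1(CO1)/C(CC/C(C)=C/CO[Si](c2ccccc2)(c2ccccc2)C(C)(C)C)=C(\C)CCCC(C)(C)C=O | intermediate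
17 | (7E,11E)-13-[(tert-butyldiphenylsilyl)oxy]-3,3,7,11-tetramethyl-8-(2-methyloxiran-2-yl)-1-nitrotrideca-7,11-dien-2-ol | CC1(CO1)/C(CC/C(C)=C/CO[Si](c2ccccc2)(c2ccccc2)C(C)(C)C)=C(\C)CCCC(C)(C)C(O)C[N+](=O)[O-] | intermediate
18 | (7E,11E)-13-[(tert-butyldiphenylsilyl)oxy]-3,3,7,11-tetramethyl-8-(2-methyloxiran-2-yl)-1-nitrotrideca-7,11-dien-2-yl methanesulfonate | CC1(CO1)/C(CC/C(C)=C/CO[Si](c2ccccc2)(c2ccccc2)C(C)(C)C)=C(\C)CCCC(C)(C)C(OS(C)(=O)=O)C[N+](=O)[O-] | intermediate
19 | tert-butyl{[(2E,6E,12E)-3,7,11,11-tetramethyl-6-(2-methyloxiran-2-yl)-13-nitrotrideca-2,6,12-trien-1-yl]oxy}diphenylsilane | CC1(CO1)/C(CC/C(C)=C/CO[Si](c2ccccc2)(c2ccccc2)C(C)(C)C)=C(\C)CCCC(C)(C)/C=C/[N+](=O)[O-] | intermediate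
20 | (3E,9E)-3-{(3E)-5-[(tert-butyldiphenylsilyl)oxy]-3-methylpent-3-en-1-yl}-2,4,8,8-tetramethyl-10-nitrodeca-3,9-dienal (racemic at C2) | O=CC(C)/C(CC/C(C)=C/CO[Si](c1ccccc1)(c1ccccc1)C(C)(C)C)=C(\C)CCCC(C)(C)/C=C/[N+](=O)[O-] | intermediate
21 | tert-butyl({(1E,3E,9E)-3-{(3E)-5-[(tert-butyldiphenylsilyl)oxy]-3-methylpent-3-en-1-yl}-2,4,8,8-tetramethyl-10-nitrodeca-1,3,9-trien-1-yl}oxy)dimethylsilane | CC(C)(C)[Si](C)(C)O/C=C(\C)/C(CC/C(C)=C/CO[Si](c1ccccc1)(c1ccccc1)C(C)(C)C)=C(\C)CCCC(C)(C)/C=C/[N+](=O)[O-] | intermediate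
22 | 7α-[(tert-butyldimethylsilyl)oxy]-15-[(tert-butyldiphenylsilyl)oxy]-6α-nitrolabda-8,13E-diene (5α-H, 10β-methyl, trans-fused) | CC1=C(CC/C(C)=C/CO[Si](c3ccccc3)(c4ccccc4)C(C)(C)C)[C@@]2(C)CCCC(C)(C)[C@@H]2[C@@H]([N+](=O)[O-])[C@H]1O[Si](C)(C)C(C)(C)C | intermediate
23 | 7α-[(tert-butyldimethylsilyl)oxy]-15-[(tert-butyldiphenylsilyl)oxy]labda-8,13E-dien-6-one oxime | CC1=C(CC/C(C)=C/CO[Si](c3ccccc3)(c4ccccc4)C(C)(C)C)[C@@]2(C)CCCC(C)(C)[C@@H]2C(=NO)[C@H]1O[Si](C)(C)C(C)(C)C | intermediate
24 | 7α-[(tert-butyldimethylsilyl)oxy]-15-[(tert-butyldiphenylsilyl)oxy]labda-8,13E-dien-6-one | CC1=C(CC/C(C)=C/CO[Si](c3ccccc3)(c4ccccc4)C(C)(C)C)[C@@]2(C)CCCC(C)(C)[C@@H]2C(=O)[C@H]1O[Si](C)(C)C(C)(C)C | intermediate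
25 | 7α-[(tert-butyldimethylsilyl)oxy]-15-[(tert-butyldiphenylsilyl)oxy]labda-8,13E-dien-6β-ol | CC1=C(CC/C(C)=C/CO[Si](c3ccccc3)(c4ccccc4)C(C)(C)C)[C@@]2(C)CCCC(C)(C)[C@@H]2[C@H](O)[C@H]1O[Si](C)(C)C(C)(C)C | intermediate
26 | lithium 7α-[(tert-butyldimethylsilyl)oxy]-15-[(tert-butyldiphenylsilyl)oxy]labda-8,13E-dien-6β-olate | CC1=C(CC/C(C)=C/CO[Si](c3ccccc3)(c4ccccc4)C(C)(C)C)[C@@]2(C)CCCC(C)(C)[C@@H]2[C@H]([O-])[C@H]1O[Si](C)(C)C(C)(C)C.[Li+] | intermediate
27 | 7α-[(tert-butyldimethylsilyl)oxy]-15-[(tert-butyldiphenylsilyl)oxy]labda-8,13E-dien-6β-yl 3-methylbutanoate | CC1=C(CC/C(C)=C/CO[Si](c3ccccc3)(c4ccccc4)C(C)(C)C)[C@@]2(C)CCCC(C)(C)[C@@H]2[C@H](OC(=O)CC(C)C)[C@H]1O[Si](C)(C)C(C)(C)C | intermediate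
28 | (5S,6S,7S,10S)-7,15-dihydroxylabda-8,13E-dien-6-yl 3-methylbutanoate (6β-ester, 7α-alcohol; CNP0173680.1) | CC1=C(CC/C(C)=C/CO)[C@@]2(C)CCCC(C)(C)[C@@H]2[C@H](OC(=O)CC(C)C)[C@H]1O | target

**Count**

Total: 17 steps. Longest linear sequence: 17 steps (1 to 28); 7 and 10 are bought and enter at steps 5 and 7.

**Steps most likely to fail**

Step 13 (Proposed new method). What may go wrong: the catalyst may discriminate the two faces poorly, an uncatalysed background cycloaddition may erode the enantiomeric purity, or a stepwise Michael addition with silyl transfer to the nitronate may lose control at C7. The fallback gives up asymmetric induction and uses only known chemistry. It sets out from 21, which is heated without catalyst in toluene at 80 °C, the established thermal intramolecular Diels–Alder reaction of (E)-nitro trienes. This should give the trans-fused adduct as a racemate, that is 22 together with its mirror image ent-22 F1. The two are separated by preparative chromatography on a chiral stationary phase (cellulose tris(3,5-dimethylphenylcarbamate)), and the route is rejoined at 22.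

Step 14. What may go wrong: reduction of the hindered nitro group may be slow, a transient nitronate may eliminate the C7 silyloxy group, or the β,γ-double bond may move into conjugation with the new ketone. The fallback avoids any carbanion at C6. It sets out from 22, which is reduced with Zn dust in AcOH–THF to 6α-amino-7α-[(tert-butyldimethylsilyl)oxy]-15-[(tert-butyldiphenylsilyl)oxy]labda-8,13E-diene F2. Condensation of F2 with 3,5-di-tert-butyl-1,2-benzoquinone in MeOH–THF, followed by the spontaneous prototropic shift, gives the N-(3,5-di-tert-butyl-2-hydroxyphenyl) ketimine of 24 F3. Hydrolysis of F3 with aqueous oxalic acid comes back to the route at 24.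

Step 15. What may go wrong: the polar effect of the axial C7–O bond favours β attack and opposes steric control, so facial selectivity may be poor or the reduction may stall. The fallback replaces steric control by intramolecular hydride delivery. It sets out from 24, whose secondary silyl ether is cleaved selectively with pyridinium p-toluenesulfonate in MeOH to give 15-[(tert-butyldiphenylsilyl)oxy]-7α-hydroxylabda-8,13E-dien-6-one F4. Hydroxyl-directed reduction of F4 with Me4NBH(OAc)3 in MeCN–AcOH at −20 °C delivers hydride from the α face and should give 15-[(tert-butyldiphenylsilyl)oxy]labda-8,13E-diene-6β,7α-diol F5. Selective silylation of the less hindered 7α-hydroxyl of F5 (TBSCl, imidazole, DMF) comes back to the route at 25.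

Further compounds
F1 | step 13 | ent-22, the enantiomer of 22 | CC1=C(CC/C(C)=C/CO[Si](c3ccccc3)(c4ccccc4)C(C)(C)C)[C@]2(C)CCCC(C)(C)[C@H]2[C@H]([N+](=O)[O-])[C@@H]1O[Si](C)(C)C(C)(C)C
F2 | step 14 | 6α-amino-7α-[(tert-butyldimethylsilyl)oxy]-15-[(tert-butyldiphenylsilyl)oxy]labda-8,13E-diene | CC1=C(CC/C(C)=C/CO[Si](c3ccccc3)(c4ccccc4)C(C)(C)C)[C@@]2(C)CCCC(C)(C)[C@@H]2[C@@H](N)[C@H]1O[Si](C)(C)C(C)(C)C
F3 | step 14 | N-(3,5-di-tert-butyl-2-hydroxyphenyl) ketimine of 24 | CC1=C(CC/C(C)=C/CO[Si](c3ccccc3)(c4ccccc4)C(C)(C)C)[C@@]2(C)CCCC(C)(C)[C@@H]2C(=Nc3cc(C(C)(C)C)cc(C(C)(C)C)c3O)[C@H]1O[Si](C)(C)C(C)(C)C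
F4 | step 15 | 15-[(tert-butyldiphenylsilyl)oxy]-7α-hydroxylabda-8,13E-dien-6-one | CC1=C(CC/C(C)=C/CO[Si](c3ccccc3)(c4ccccc4)C(C)(C)C)[C@@]2(C)CCCC(C)(C)[C@@H]2C(=O)[C@H]1O
F5 | step 15 | 15-[(tert-butyldiphenylsilyl)oxy]labda-8,13E-diene-6β,7α-diol | CC1=C(CC/C(C)=C/CO[Si](c3ccccc3)(c4ccccc4)C(C)(C)C)[C@@]2(C)CCCC(C)(C)[C@@H]2[C@H](O)[C@H]1O
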